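The numbers in the tables stem from a simulated flask for an exercise, and the scatter is random.

28.03 mM of Prd stand in the dusk run at 22 min, so of the 40.0 mM of Rgt charged, the limiting reagent there, 12.0 mM remain as Rgt, and you want one rate that closes that ledger on the next flask too.

| setting | dusk | midnight | autumn | winter | summer |
|---|---|---|---|---|---|
| Sub | 50.0 mM | 20.0 mM | 50.0 mM | 150 mM | 100 mM |
| Rgt | 40.0 mM | 10.0 mM | 120 mM | 40.0 mM | 120 mM |
| time |  |  |  |  | 22 min |

- dusk run (time / min: [Prd] / mM): 0.88: 2.38; 2.0: 4.96; 4.4: 9.54; 9.8: 17.53; 22: 28.03
- midnight run (time / min: [Prd] / mM): 0.88: 0.24; 2.0: 0.29; 4.4: 2.03; 9.8: 3.76; 22: 6.32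
- autumn run (time / min: [Prd] / mM): 0.88: 4.75; 2.0: 9.76; 4.4: 19.94; 9.8: 35.12; 22: 49.08
- winter run (time / min: [Prd] / mM): 0.88: 3.55; 2.0: 8.32; 4.4: 16.18; 9.8: 27.40; 22: 37.64

(readings scatter by 0.2 mM)

- Overall: Sub + Rgt -> Prd.
- Constant volume, constant temperature.
- Readings of a species count what is bound in complexes too.
- An order is taken over about fifteen percent of the charge, up and down.

- how the opening rate goes with [Sub] round the charge of the dusk run: the exponent of the rate at two percent of Sub gone to Prd (one fixed amount of Prd, the same in the runs compared)
- how the opening rate goes with [Rgt] round the charge of the dusk run: the exponent of the rate at two percent of Sub gone to Prd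
- the midnight run starts with 30.0 mM less of Sub and of Rgt than the dusk run, and with no Prd. Compared where both hold the same amount of Sub, once fifteen percent of what the midnight run was charged with has turned into Prd, is the midnight run faster, slower or alike (within a tenth)?
- Prd in the summer run at 22 min, as a share of the Sub charged

First, the terms of the ledger. Going from the dusk run to the winter run multiplies the Sub charge by 3.00 and the Prd at 2.0 min by 1.68, my reading of an exponent of 0.471, near a half. The autumn run, with its Rgt charge raised by the same factor, gives 0.616 for Rgt over that wide step. In the dusk and winter runs, though, Rgt falls below its dusk charge as they proceed, so I bet on first order there. The rate is then a clock times Rgt times the root of Sub over the dusk charge of Sub.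

Each Sub lost takes one Rgt, so Sub minus Rgt stays fixed, and the rate integrates in closed form. Let y be that root, Y its starting value, and a the root of the Sub excess over the dusk charge of Sub. Then clock × a × t = ln[(Y − a)(y + a) / ((Y + a)(y − a))].

For the dusk run, Y is 1, a is 0.447, and the last reading gives y as 0.663. So the clock, the pseudo-first-order constant of Rgt at the dusk charge of Sub, reads 0.0687 /min.

The forecast gives the Sub order as 0.4 (0.28 to 0.52), lower than my reading, and the Rgt order as 0.63 (0.5 to 0.75). It calls the midnight run alike and puts the summer run at 80 % (74 % to 86 %), holding that “the rate is saturating”.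

The flask gives 0.56 and 0.78, each above the forecast's range, the midnight run alike, and the summer run at 81.1 %.

    Sub + Rgt → Prd + Byp (10.74 /M/min)
    2 Rgt ⇌ Rgt2, settled at all times (8.670 /M)
    2 Sub ⇌ Sub2, settled at all times (282.0 /M)

The root in the clock's rate stands for Sub2: with the joining of 2 Sub the Sub order is 0.56, and without it 1.0. Now run the clock forward to where Prd is a quarter of the Sub charged. In the dusk run it gives 5.87 min, and the flask took 6.22 min. In the winter run, with a at 1.48 and Y at 1.73, it gives 25.7 min, and the flask took 21.9 min.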